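**Plan**
- **Labels:** hub ring C carries OH at C3, the arm oxygens at C1 and C5, and the ring E oxygen at C6. Each of the two identical arms is ring B (B1–O–ring A, OH at B3 and B5, B4–O–hub, B6–G1 of ring G). Ring E is 4-chloro-3,5-dihydroxyphenyl.
- **Cuts, in retrosynthetic order:** nineteen O–CH3 bonds (every phenol is masked as a methyl ether), the hub C6–O–E1 ether, the two B4–O–hub ethers, the G1–G2 bond of ring G, the C4–C5 bond of the resulting hexanoate chain, and the A1–O–B1 ether.
- **Enabling feature:** ring G is a phloroglucinol ring held to B6 through G1. Its atoms G2-G3-G4-G5-G6-G1 are therefore C1–C6 of a 3,5-dioxohexanoate whose C6 is a benzylic CH2 on B6. Claisen closure of G1–G2 grows ring G around a bond that already exists.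
- **Forward order:** the ring B bromide is formylated at B6 and ring A is attached at B1 (Ullmann). The aldehyde is homologated and extended with acetoacetate dianion, and ring G is closed. Methylation and debenzylation then give the arm phenol. Two arms displace the fluorides of a 2,6-difluorobenzaldehyde hub, and Baeyer–Villiger oxidation turns its CHO into the C6 phenol. Ring E is added (Chan–Lam) and all methyl ethers are cleaved.
- **Stereochemistry:** there is none to set. The target has no stereocentre, the B6–G1 axes are not stereogenic because ring G is symmetric, and the one transient carbinol centre is oxidised away.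

Key step: step 7

Assumption: the target is treated as achiral. All compounds marked as starting material in the compound list are taken to be purchasable.

Notation: ArB = 3-(benzyloxy)-2,4-dimethoxy-6-(2,4,6-trimethoxyphenoxy)phenyl. arm = 2,2',4,4',6'-pentamethoxy-6-(2,4,6-trimethoxyphenoxy)-[1,1'-biphenyl]-3-yl, and "arm-oxy" is this group bound through the oxygen on its C3 (= B4).

Step 1
Reactants: 1 4-bromo-2,6-dimethoxyphenol
Product: 2 2-(benzyloxy)-5-bromo-1,3-dimethoxybenzene
Conditions: BnBr, K2CO3, DMF, 60 °C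
Reagents that add atoms: benzyl bromide, BrCc1ccccc1
Why: Williamson etherification puts the only hydrogenolysable group of the route on the future B4 oxygen, so that this oxygen alone can be released in step 9 without any selective demethylation.

Step 2
Reactants: 2 2-(benzyloxy)-5-bromo-1,3-dimethoxybenzene
Product: 4 3-(benzyloxy)-6-bromo-2,4-dimethoxybenzaldehyde, via aryl iminium chloride 3 (not isolated)
Conditions: POCl3, DMF, 0 to 90 °C; then ice-water
Reagents that add atoms: N,N-dimethylformamide, CN(C)C=O; water, O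
Why: Vilsmeier–Haack formylation can only strike the two equivalent free positions of 2, each ortho to one methoxy group and para to the other, so the carbon substituent should land on B6 next to the bromine at B1 as a single regioisomer while the benzyl ether survives.

Step 3
Reactants: 4 3-(benzyloxy)-6-bromo-2,4-dimethoxybenzaldehyde; 5 2,4,6-trimethoxyphenol
Product: 6 3-(benzyloxy)-2,4-dimethoxy-6-(2,4,6-trimethoxyphenoxy)benzaldehyde
Conditions: CuI (10 mol %), picolinic acid (20 mol %), K3PO4, DMSO, 90 °C, Ar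
Reagents that add atoms: none
Why: The copper-catalysed Ullmann diaryl ether synthesis uses the electron-rich, di-ortho-substituted ring A phenol as nucleophile and a bromide with a single ortho neighbour that is activated by that ortho formyl group, which is the polarity that tolerates hindered phenols best.

Step 4
Reactants: 6 3-(benzyloxy)-2,4-dimethoxy-6-(2,4,6-trimethoxyphenoxy)benzaldehyde
Product: 8 2-(ArB)acetaldehyde, via enol ether 7 (not isolated)
Conditions: MeOCH2PPh3Cl, KOtBu, THF, 0 °C to rt; then 2 M HCl, 40 °C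
Reagents that add atoms: (methoxymethyl)triphenylphosphonium chloride, COC[P+](c1ccccc1)(c1ccccc1)c1ccccc1.[Cl-]; water, O
Why: Wittig methoxymethylenation of the non-enolisable aldehyde followed by acid hydrolysis of the enol ether in the same flask is the standard one-carbon homologation to an arylacetaldehyde, and the alkene geometry of 7 is lost on hydrolysis.

Step 5
Reactants: 8 2-(ArB)acetaldehyde; 9 methyl acetoacetate
Product: 11 methyl 6-(ArB)-5-hydroxy-3-oxohexanoate (racemic), via acetoacetate dianion 10 (not isolated)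
Conditions: 9, NaH then n-BuLi, THF, 0 °C; 8, −78 °C; aq NH4Cl
Reagents that add atoms: none
Why: In this aldol addition of a 1,3-dicarbonyl dianion the terminal carbon adds to the aldehyde at −78 °C faster than it deprotonates it, which avoids the enolisation that burdens acylation by an arylacetic ester, and the new carbinol centre C5 forms as a racemate that step 6 erases.

Step 6
Reactants: 11 methyl 6-(ArB)-5-hydroxy-3-oxohexanoate
Product: 12 methyl 6-(ArB)-3,5-dioxohexanoate
Conditions: Dess–Martin periodinane (1.1 equiv), CH2Cl2, 0 °C to rt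
Reagents that add atoms: none
Why: Dess–Martin oxidation converts δ-hydroxy-β-keto esters into 3,5-dioxo esters under neutral conditions that should neither dehydrate the aldol nor touch the electron-rich rings.

Step 7
Reactants: 12 methyl 6-(ArB)-3,5-dioxohexanoate
Product: 14 2-(ArB)benzene-1,3,5-triol, via cyclohexanetrione tautomer 13 (not isolated)
Conditions: Mg(OMe)2 (5 equiv), MeOH, reflux, Ar; then 1 M HCl
Reagents that add atoms: none
Why: Mg(OMe)2 first deprotonates the doubly activated C2 and C4 methylenes and folds the chain as a magnesium chelate, yet because this base equilibrates, the C4,C6-dienolate with an un-enolised ester stays accessible, its benzylic carbon C6 (future G1, acidified by the C5 ketone and ring B) adds to the ester carbonyl C1 (future G2), methoxide leaves, and trione 13 tautomerises to the aromatic triol. The closest known reaction is the intramolecular Claisen (Dieckmann-type) condensation of 3,5-dioxo esters, or of the 4-methoxy-2-pyranones derived from them, to phloroglucinols, which copies the folding of a triketide in polyketide biosynthesis. Ring G closes in the 6-(enolendo)-exo-trig mode, all six ring atoms coming from the hexanoate chain. No stereocentre is created, since G1 ends up sp2 and ring G is symmetric about the B6–G1 axis. The step needs C-acylation at C6 instead of O-acylation by the C5 enolate oxygen: the pyranone from O-acylation is reopened by methoxide whereas aromatisation to a magnesium phenolate is irreversible, a chain of this length offers no six-membered aldol alternative, and chelation of the enolised diketone slows retro-Claisen cleavage. As the B6–G1 bond has been in place since step 2, no cross-coupling ever has to join two carbons flanked by four oxygen substituents.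

Step 8
Reactants: 14 2-(ArB)benzene-1,3,5-triol
Product: 15 3-(benzyloxy)-2,2',4,4',6'-pentamethoxy-6-(2,4,6-trimethoxyphenoxy)-1,1'-biphenyl
Conditions: Me2SO4, K2CO3, acetone, reflux
Reagents that add atoms: dimethyl sulfate, COS(=O)(=O)OC
Why: Williamson-type O-methylation with the hard electrophile dimethyl sulfate under K2CO3 in acetone favours oxygen over ring carbon, as in the usual preparation of phloroglucinol trimethyl ethers.

Step 9
Reactants: 15 3-(benzyloxy)-2,2',4,4',6'-pentamethoxy-6-(2,4,6-trimethoxyphenoxy)-1,1'-biphenyl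
Product: 16 arm phenol 2,2',4,4',6'-pentamethoxy-6-(2,4,6-trimethoxyphenoxy)-[1,1'-biphenyl]-3-ol
Conditions: H2 (1 atm), 10% Pd/C, EtOAc–MeOH, rt
Reagents that add atoms: none
Why: Catalytic hydrogenolysis cleaves the single benzyl ether and leaves methyl and diaryl ethers untouched, and it is placed before any chlorine enters the molecule.

Step 10
Reactants: 16 arm phenol (2 equivalents); 17 2,6-difluoro-4-methoxybenzaldehyde
Product: 19 4-methoxy-2,6-bis(arm-oxy)benzaldehyde, via monofluoride 18 (not isolated)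
Conditions: 16 (2.1 equiv), Cs2CO3, DMSO, 110 °C, Ar
Reagents that add atoms: none
Why: Two successive nucleophilic aromatic substitutions (addition–elimination) replace both fluorides, each ortho to the formyl acceptor, by the caesium phenolate of 16, and the methoxy group of 17 sits meta to both reacting carbons, where it does not destabilise the anionic adducts.

Step 11
Reactants: 19 4-methoxy-2,6-bis(arm-oxy)benzaldehyde
Product: 21 4-methoxy-2,6-bis(arm-oxy)phenol, via aryl formate 20 (not isolated)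
Conditions: mCPBA, CH2Cl2, 0 °C to rt; then K2CO3 (cat.), MeOH, rt
Reagents that add atoms: 3-chloroperbenzoic acid, OOC(=O)c1cccc(Cl)c1
Why: Baeyer–Villiger oxidation of a benzaldehyde with three ortho/para oxygen donors proceeds by fast aryl migration to the formate, ahead of any attack on the methoxyarenes, and mild methanolysis then frees the phenol at hub carbon C6.

Step 12
Reactants: 22 2-chloro-1,3-dimethoxybenzene
Product: 24 (4-chloro-3,5-dimethoxyphenyl)boronic acid, via pinacol boronate 23 (not isolated)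
Conditions: B2pin2 (0.55 equiv), [Ir(OMe)(cod)]2 (1.5 mol %), 4,4'-di-tert-butyl-2,2'-bipyridine (3 mol %), THF, 65 °C; then NaIO4, 1 M HCl, THF–H2O, rt
Reagents that add atoms: bis(pinacolato)diboron, CC1(C)OB(OC1(C)C)B1OC(C)(C)C(C)(C)O1; water, O
Why: Iridium-catalysed C–H borylation is sterically governed and takes the only C–H of 22 without an ortho neighbour (para to chlorine), and periodate cleavage of the pinacol in the same flask releases the boronic acid.

Step 13
Reactants: 21 4-methoxy-2,6-bis(arm-oxy)phenol; 24 (4-chloro-3,5-dimethoxyphenyl)boronic acid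
Product: 25 2-(4-chloro-3,5-dimethoxyphenoxy)-5-methoxy-1,3-bis(arm-oxy)benzene (nonadecamethyl ether of the target)
Conditions: 24 (3 equiv), Cu(OAc)2 (2 equiv), pyridine, 4 Å MS, CH2Cl2, air, rt
Reagents that add atoms: none
Why: Chan–Lam coupling arylates phenols at room temperature and accepts 2,6-disubstituted phenols as long as the boronic acid has free ortho positions, as 24 has, while the aryl chloride is inert to copper under these conditions.

Step 14
Reactants: 25 nonadecamethyl ether of the target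
Product: 26 CNP0275555.0
Conditions: BBr3 (60 equiv), CH2Cl2, −78 °C to rt; then ice-water
Reagents that add atoms: none
Why: BBr3 cleaves aryl methyl ethers by complexation at oxygen and bromide attack at the methyl carbon, so the nineteen methoxy groups should fall while the five diaryl ethers, the two biaryl bonds and the aryl chloride, none of which offers an sp3 carbon to bromide, persist.

**Compound list**
1 | 4-bromo-2,6-dimethoxyphenol | COc1cc(Br)cc(OC)c1O | starting material
2 | 2-(benzyloxy)-5-bromo-1,3-dimethoxybenzene | COc1cc(Br)cc(OC)c1OCc1ccccc1 | intermediate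
3 | [3-(benzyloxy)-6-bromo-2,4-dimethoxyphenyl]methylidene(dimethyl)ammonium chloride (not isolated) | C[N+](C)=Cc1c(Br)cc(OC)c(OCc2ccccc2)c1OC.[Cl-] | intermediate
4 | 3-(benzyloxy)-6-bromo-2,4-dimethoxybenzaldehyde | O=Cc1c(Br)cc(OC)c(OCc2ccccc2)c1OC | intermediate
5 | 2,4,6-trimethoxyphenol | COc1cc(OC)c(O)c(OC)c1 | starting material
6 | 3-(benzyloxy)-2,4-dimethoxy-6-(2,4,6-trimethoxyphenoxy)benzaldehyde | O=Cc1c(Oc2c(OC)cc(OC)cc2OC)cc(OC)c(OCc2ccccc2)c1OC | intermediate
7 | 2-(benzyloxy)-1,3-dimethoxy-4-(2-methoxyethenyl)-5-(2,4,6-trimethoxyphenoxy)benzene, E/Z mixture (not isolated) | COC=Cc1c(Oc2c(OC)cc(OC)cc2OC)cc(OC)c(OCc2ccccc2)c1OC | intermediate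
8 | 2-[3-(benzyloxy)-2,4-dimethoxy-6-(2,4,6-trimethoxyphenoxy)phenyl]acetaldehyde | O=CCc1c(Oc2c(OC)cc(OC)cc2OC)cc(OC)c(OCc2ccccc2)c1OC | intermediate
9 | methyl acetoacetate | COC(=O)CC(C)=O | starting material
10 | sodium lithium dianion of methyl acetoacetate (not isolated) | [Na+].[Li+].COC([O-])=CC([O-])=C | intermediate
11 | methyl 6-[3-(benzyloxy)-2,4-dimethoxy-6-(2,4,6-trimethoxyphenoxy)phenyl]-5-hydroxy-3-oxohexanoate, racemic | COC(=O)CC(=O)CC(O)Cc1c(Oc2c(OC)cc(OC)cc2OC)cc(OC)c(OCc2ccccc2)c1OC | intermediate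
12 | methyl 6-[3-(benzyloxy)-2,4-dimethoxy-6-(2,4,6-trimethoxyphenoxy)phenyl]-3,5-dioxohexanoate | COC(=O)CC(=O)CC(=O)Cc1c(Oc2c(OC)cc(OC)cc2OC)cc(OC)c(OCc2ccccc2)c1OC | intermediate
13 | 2-[3-(benzyloxy)-2,4-dimethoxy-6-(2,4,6-trimethoxyphenoxy)phenyl]cyclohexane-1,3,5-trione (not isolated) | O=C1CC(=O)C(c2c(Oc3c(OC)cc(OC)cc3OC)cc(OC)c(OCc3ccccc3)c2OC)C(=O)C1 | intermediate
14 | 2-[3-(benzyloxy)-2,4-dimethoxy-6-(2,4,6-trimethoxyphenoxy)phenyl]benzene-1,3,5-triol | Oc1cc(O)c(-c2c(Oc3c(OC)cc(OC)cc3OC)cc(OC)c(OCc3ccccc3)c2OC)c(O)c1 | intermediate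
15 | 3-(benzyloxy)-2,2',4,4',6'-pentamethoxy-6-(2,4,6-trimethoxyphenoxy)-1,1'-biphenyl | COc1cc(OC)c(-c2c(Oc3c(OC)cc(OC)cc3OC)cc(OC)c(OCc3ccccc3)c2OC)c(OC)c1 | intermediate
16 | 2,2',4,4',6'-pentamethoxy-6-(2,4,6-trimethoxyphenoxy)-[1,1'-biphenyl]-3-ol (arm phenol) | COc1cc(OC)c(-c2c(Oc3c(OC)cc(OC)cc3OC)cc(OC)c(O)c2OC)c(OC)c1 | intermediate
17 | 2,6-difluoro-4-methoxybenzaldehyde | COc1cc(F)c(C=O)c(F)c1 | starting material
18 | 2-(arm-oxy)-6-fluoro-4-methoxybenzaldehyde (not isolated) | COc1cc(F)c(C=O)c(Oc2c(OC)cc(Oc3c(OC)cc(OC)cc3OC)c(-c3c(OC)cc(OC)cc3OC)c2OC)c1 | intermediate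
19 | 4-methoxy-2,6-bis(arm-oxy)benzaldehyde | COc1cc(Oc2c(OC)cc(Oc3c(OC)cc(OC)cc3OC)c(-c3c(OC)cc(OC)cc3OC)c2OC)c(C=O)c(Oc2c(OC)cc(Oc3c(OC)cc(OC)cc3OC)c(-c3c(OC)cc(OC)cc3OC)c2OC)c1 | intermediate
20 | 4-methoxy-2,6-bis(arm-oxy)phenyl formate (not isolated) | COc1cc(Oc2c(OC)cc(Oc3c(OC)cc(OC)cc3OC)c(-c3c(OC)cc(OC)cc3OC)c2OC)c(OC=O)c(Oc2c(OC)cc(Oc3c(OC)cc(OC)cc3OC)c(-c3c(OC)cc(OC)cc3OC)c2OC)c1 | intermediate
21 | 4-methoxy-2,6-bis(arm-oxy)phenol | COc1cc(Oc2c(OC)cc(Oc3c(OC)cc(OC)cc3OC)c(-c3c(OC)cc(OC)cc3OC)c2OC)c(O)c(Oc2c(OC)cc(Oc3c(OC)cc(OC)cc3OC)c(-c3c(OC)cc(OC)cc3OC)c2OC)c1 | intermediate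
22 | 2-chloro-1,3-dimethoxybenzene | COc1cccc(OC)c1Cl | starting material
23 | 2-(4-chloro-3,5-dimethoxyphenyl)-4,4,5,5-tetramethyl-1,3,2-dioxaborolane (not isolated) | COc1cc(B2OC(C)(C)C(C)(C)O2)cc(OC)c1Cl | intermediate
24 | (4-chloro-3,5-dimethoxyphenyl)boronic acid | COc1cc(B(O)O)cc(OC)c1Cl | intermediate
25 | 2-(4-chloro-3,5-dimethoxyphenoxy)-5-methoxy-1,3-bis(arm-oxy)benzene | COc1cc(Oc2c(OC)cc(Oc3c(OC)cc(OC)cc3OC)c(-c3c(OC)cc(OC)cc3OC)c2OC)c(Oc2cc(OC)c(Cl)c(OC)c2)c(Oc2c(OC)cc(Oc3c(OC)cc(OC)cc3OC)c(-c3c(OC)cc(OC)cc3OC)c2OC)c1 | intermediate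
26 | CNP0275555.0, 4-(4-chloro-3,5-dihydroxyphenoxy)-3,5-bis[2,6-dihydroxy-4-(2,4,6-trihydroxyphenoxy)-3-(2,4,6-trihydroxyphenyl)phenoxy]phenol | Oc1cc(O)c(Oc2cc(O)c(Oc3cc(O)cc(Oc4c(O)cc(Oc5c(O)cc(O)cc5O)c(-c5c(O)cc(O)cc5O)c4O)c3Oc3cc(O)c(Cl)c(O)c3)c(O)c2-c2c(O)cc(O)cc2O)c(O)c1 | target

**Step count**
- Total step count: 14.
- Longest linear sequence: 13 (steps 1–11, 13 and 14). Step 12 is a one-step side branch.

**The three steps most likely to fail**

**Step 7 (closure of ring G).**
- Risk: deprotonation at C6 may be too slow, because the tetra-oxygenated ring B is twisted out of conjugation and stabilises the carbanion little. The reaction could then stall at lactonisation, or retro-Claisen fragmentation of the diketone could take over.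
- Fallback: it sets out from 12 and removes the competing acidity at C2.
- DBU in refluxing toluene lactonises 12 to 6-(ArB-methyl)-4-hydroxy-2H-pyran-2-one F1.
- Me2SO4 and K2CO3 in acetone give 6-(ArB-methyl)-4-methoxy-2H-pyran-2-one F2.
- NaOMe in MeOH (sealed tube, 120–150 °C) opens the lactone to methyl (2E)-6-(ArB)-3-methoxy-5-oxohex-2-enoate F3.
- In F3 the ester lies cis to the ketone chain and C2 can no longer be deprotonated, so the C6 enolate forms as a simple monoanion. It closes the same G1–G2 bond to give 2-(ArB)-5-methoxybenzene-1,3-diol F4.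
- Methylation under the conditions of step 8 brings the route back at 15.

**Step 10 (double substitution at the hub).**
- Risk: the second addition–elimination may stall. The formyl group is only a moderate acceptor, is weakened by the para methoxy group, and becomes flanked by a bulky aryloxy group after the first substitution. Meanwhile the electron-rich phenolate slowly oxidises at the temperature required.
- Fallback: it sets out from 16 and exchanges the acceptor for a nitro group.
- Purchased 1,3-difluoro-5-methoxy-2-nitrobenzene reacts with 16 (K2CO3, DMF, 70 °C) through 1-(arm-oxy)-3-fluoro-5-methoxy-2-nitrobenzene F5 to 1,3-bis(arm-oxy)-5-methoxy-2-nitrobenzene F6.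
- H2 over Pd/C gives 2,6-bis(arm-oxy)-4-methoxyaniline F7.
- NaNO2 and H2SO4 in aqueous MeCN at 0 °C give 2,6-bis(arm-oxy)-4-methoxybenzenediazonium hydrogen sulfate F8.
- Cu2O and Cu(NO3)2 in water convert F8 into the phenol by copper-mediated hydroxy-dediazoniation. Closure of the aryl radical onto ring B is blocked because B3 and B5 are both substituted.
- The route is rejoined at 21, so steps 10 and 11 are bypassed.

**Step 13 (ring E on the crowded hub phenol).**
- Risk: binding of the phenol to copper between two large aryloxy groups may be slow. Protodeboronation and homocoupling of the boronic acid, and oxidation of the 4-methoxyphenol unit by divalent copper and air, could then win.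
- Fallback: it sets out from 21 and 24 and replaces the oxidative copper coupling by a metal-free ligand coupling at trivalent iodine.
- N-Iodosuccinimide in MeCN converts 24 into 2-chloro-5-iodo-1,3-dimethoxybenzene F9.
- mCPBA and TsOH·H2O in MeCN give (4-chloro-3,5-dimethoxyphenyl)(hydroxy)(tosyloxy)-λ3-iodane F10.
- 1,3,5-Trimethoxybenzene added to the same flask gives (4-chloro-3,5-dimethoxyphenyl)(2,4,6-trimethoxyphenyl)iodonium tosylate F11.
- The potassium phenolate of 21 (KOtBu, THF–toluene, 40 °C) should take up the less electron-rich aryl group, while the trimethoxyphenyl group stays on iodine.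
- The route is rejoined at 25.

**Further compounds**
F1 | step 7 | 6-{[3-(benzyloxy)-2,4-dimethoxy-6-(2,4,6-trimethoxyphenoxy)phenyl]methyl}-4-hydroxy-2H-pyran-2-one | O=c1cc(O)cc(Cc2c(Oc3c(OC)cc(OC)cc3OC)cc(OC)c(OCc3ccccc3)c2OC)o1
F2 | step 7 | 6-{[3-(benzyloxy)-2,4-dimethoxy-6-(2,4,6-trimethoxyphenoxy)phenyl]methyl}-4-methoxy-2H-pyran-2-one | O=c1cc(OC)cc(Cc2c(Oc3c(OC)cc(OC)cc3OC)cc(OC)c(OCc3ccccc3)c2OC)o1
F3 | step 7 | methyl (2E)-6-[3-(benzyloxy)-2,4-dimethoxy-6-(2,4,6-trimethoxyphenoxy)phenyl]-3-methoxy-5-oxohex-2-enoate | COC(=O)/C=C(/OC)CC(=O)Cc1c(Oc2c(OC)cc(OC)cc2OC)cc(OC)c(OCc2ccccc2)c1OC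
F4 | step 7 | 2-[3-(benzyloxy)-2,4-dimethoxy-6-(2,4,6-trimethoxyphenoxy)phenyl]-5-methoxybenzene-1,3-diol | COc1cc(O)c(-c2c(Oc3c(OC)cc(OC)cc3OC)cc(OC)c(OCc3ccccc3)c2OC)c(O)c1
F5 | step 10 | 1-(arm-oxy)-3-fluoro-5-methoxy-2-nitrobenzene | COc1cc(F)c([N+](=O)[O-])c(Oc2c(OC)cc(Oc3c(OC)cc(OC)cc3OC)c(-c3c(OC)cc(OC)cc3OC)c2OC)c1
F6 | step 10 | 1,3-bis(arm-oxy)-5-methoxy-2-nitrobenzene | COc1cc(Oc2c(OC)cc(Oc3c(OC)cc(OC)cc3OC)c(-c3c(OC)cc(OC)cc3OC)c2OC)c([N+](=O)[O-])c(Oc2c(OC)cc(Oc3c(OC)cc(OC)cc3OC)c(-c3c(OC)cc(OC)cc3OC)c2OC)c1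
F7 | step 10 | 2,6-bis(arm-oxy)-4-methoxyaniline | COc1cc(Oc2c(OC)cc(Oc3c(OC)cc(OC)cc3OC)c(-c3c(OC)cc(OC)cc3OC)c2OC)c(N)c(Oc2c(OC)cc(Oc3c(OC)cc(OC)cc3OC)c(-c3c(OC)cc(OC)cc3OC)c2OC)c1
F8 | step 10 | 2,6-bis(arm-oxy)-4-methoxybenzenediazonium hydrogen sulfate | COc1cc(Oc2c(OC)cc(Oc3c(OC)cc(OC)cc3OC)c(-c3c(OC)cc(OC)cc3OC)c2OC)c([N+]#N)c(Oc2c(OC)cc(Oc3c(OC)cc(OC)cc3OC)c(-c3c(OC)cc(OC)cc3OC)c2OC)c1.OS(=O)(=O)[O-]
F9 | step 13 | 2-chloro-5-iodo-1,3-dimethoxybenzene | COc1cc(I)cc(OC)c1Cl
F10 | step 13 | (4-chloro-3,5-dimethoxyphenyl)(hydroxy)(tosyloxy)-λ3-iodane | COc1cc(I(O)OS(=O)(=O)c2ccc(C)cc2)cc(OC)c1Cl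
F11 | step 13 | (4-chloro-3,5-dimethoxyphenyl)(2,4,6-trimethoxyphenyl)iodonium 4-methylbenzenesulfonate | COc1cc(OC)c([I+]c2cc(OC)c(Cl)c(OC)c2)c(OC)c1.Cc1ccc(cc1)S(=O)(=O)[O-]
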